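**Retrosynthetic overview**
Feature: ring A carries four contiguous substituents, C1-OH, C2-CH2CH2 (to ring D), C3-O-ring B and C4-OMe, with OH and OMe para. This is the pattern left when an oxygen nucleophile adds to the β-carbon C3 of a 2-alkyl-4,4-dimethoxycyclohexa-2,5-dienone and one methanol is lost.
Last disconnection: the O(ring B)-C3(ring A) bond. A fluoride-released ring B phenoxide adds to the ring A p-quinone monoketal, which closes the only new ring (the 18-membered macrocycle) and restores aromatic ring A.
Before that: the two CH2CH2 bridges (B-C first, then A-D) come from Wittig olefinations on a ring C-O-ring D core. One hydrogenation saturates both and also frees the ring A phenol.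
First bond: the ring C-O-ring D ether, by SNAr of mono-MOM protocatechualdehyde on 4-fluorobenzonitrile. All four benzene rings are bought, so the order is open chain A-D-C-B, then the macrocycle.
Key step: step 15

Remark: the Wittig products are E/Z mixtures and their SMILES carry no alkene descriptor, because both C=C bonds are hydrogenated later. The target has no stereocentre.

Step 1
Reactants: 1 3,4-dihydroxybenzaldehyde (ring C)
Product: 2 3-hydroxy-4-(methoxymethoxy)benzaldehyde
Conditions: MOMCl (1.05 equiv), K2CO3 (1.1 equiv), acetone, 0 °C to rt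
Reagents that add atoms: chloromethyl methyl ether (MOMCl), COCCl
Why: Williamson-type O-alkylation under acidity control: the 4-OH is conjugated with the para formyl group and is the more acidic phenol, so a slight excess of weak base and one equivalent of MOMCl should alkylate that oxygen preferentially.

Step 2
Reactants: 2 3-hydroxy-4-(methoxymethoxy)benzaldehyde, 3 4-fluorobenzonitrile (ring D)
Product: 4 4-[5-formyl-2-(methoxymethoxy)phenoxy]benzonitrile
Conditions: K2CO3, DMF, 110-120 °C
Reagents that add atoms: none
Why: SNAr via a Meisenheimer adduct: the remaining 3-phenoxide displaces fluoride para to the nitrile, while the MOM acetal and the non-enolizable aldehyde are inert to carbonate in hot DMF.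

Step 3
Reactants: 5 3-hydroxybenzaldehyde (ring B)
Product: 6 3-(triisopropylsilyloxy)benzaldehyde
Conditions: TIPSCl, imidazole, DMF, rt
Reagents that add atoms: triisopropylsilyl chloride (TIPSCl), CC(C)[Si](Cl)(C(C)C)C(C)C
Why: Imidazole-promoted O-silylation of a phenol; the bulky aryl TIPS ether should survive hydride, amide base, ylide and hydrogenation conditions and still fall quickly to fluoride in step 15.

Step 4
Reactants: 6 3-(triisopropylsilyloxy)benzaldehyde
Product: 7 [3-(triisopropylsilyloxy)phenyl]methanol
Conditions: NaBH4, MeOH/THF, 0 °C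
Reagents that add atoms: none
Why: Chemoselective borohydride reduction of an aromatic aldehyde to the benzylic alcohol, which leaves the silyl ether untouched at 0 °C.

Step 5
Reactants: 7 [3-(triisopropylsilyloxy)phenyl]methanol
Product: 8 3-(triisopropylsilyloxy)benzyl bromide
Conditions: CBr4, PPh3, CH2Cl2, 0 °C
Reagents that add atoms: carbon tetrabromide, BrC(Br)(Br)Br
Why: Appel reaction: the alcohol is activated as an alkoxyphosphonium ion and displaced by bromide (SN2) under essentially neutral conditions that spare the silyl ether.

Step 6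
Reactants: 8 3-(triisopropylsilyloxy)benzyl bromide
Product: 9 [3-(triisopropylsilyloxy)benzyl]triphenylphosphonium bromide
Conditions: PPh3, toluene, reflux
Reagents that add atoms: triphenylphosphine, c1ccc(cc1)P(c1ccccc1)c1ccccc1
Why: SN2 quaternization of PPh3 by a primary benzylic bromide, with the salt expected to precipitate from toluene.

Step 7
Reactants: 9 [3-(triisopropylsilyloxy)benzyl]triphenylphosphonium bromide, 4 4-[5-formyl-2-(methoxymethoxy)phenoxy]benzonitrile
Product: 11 B-C stilbene nitrile 4-[2-(methoxymethoxy)-5-{2-[3-(triisopropylsilyloxy)phenyl]ethenyl}phenoxy]benzonitrile (E/Z mixture), via ring B benzylidenetriphenylphosphorane 10 (not isolated)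
Conditions: NaN(SiMe3)2, THF, -78 to 0 °C; then 4, -78 °C to rt
Reagents that add atoms: none
Why: Wittig olefination: the semistabilized benzylidene ylide, made with a non-nucleophilic amide base that does not attack silicon, condenses with the aldehyde much faster than it could add to the aryl nitrile, and the alkene geometry is irrelevant.

Step 8
Reactants: 11 B-C stilbene nitrile
Product: 13 B-C stilbene aldehyde 4-[2-(methoxymethoxy)-5-{2-[3-(triisopropylsilyloxy)phenyl]ethenyl}phenoxy]benzaldehyde (E/Z mixture), via N-diisobutylaluminium aldimine 12 (not isolated)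
Conditions: i-Bu2AlH (1.3 equiv), CH2Cl2, -78 °C; then aq. KNaC4H4O6 (potassium sodium tartrate), rt; brief stirring with 5% aq. citric acid
Reagents that add atoms: water, O
Why: Partial reduction of a nitrile with i-Bu2AlH: a single hydride transfer gives the N-aluminated aldimine, which resists further reduction at low temperature and is hydrolysed to the aldehyde at a pH that the MOM acetal and the TIPS ether tolerate.

Step 9
Reactants: 14 2-hydroxy-5-methoxybenzaldehyde (ring A)
Product: 15 2-(benzyloxy)-5-methoxybenzaldehyde
Conditions: BnBr, K2CO3, DMF, rt to 50 °C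
Reagents that add atoms: benzyl bromide, BrCc1ccccc1
Why: Williamson ether synthesis on the phenoxide; benzyl is chosen because it leaves in the same hydrogenation that saturates the alkenes.

Step 10
Reactants: 15 2-(benzyloxy)-5-methoxybenzaldehyde
Product: 16 [2-(benzyloxy)-5-methoxyphenyl]methanol
Conditions: NaBH4, MeOH, 0 °C
Reagents that add atoms: none
Why: Borohydride reduction of an aromatic aldehyde to the benzylic alcohol, with both aryl ethers inert.

Step 11
Reactants: 16 [2-(benzyloxy)-5-methoxyphenyl]methanol
Product: 17 [2-(benzyloxy)-5-methoxybenzyl]triphenylphosphonium bromide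
Conditions: PPh3·HBr, MeCN, reflux
Reagents that add atoms: triphenylphosphine hydrobromide, Br.c1ccc(cc1)P(c1ccccc1)c1ccccc1
Why: Direct phosphonium salt formation from an electron-rich benzylic alcohol: HBr turns OH into a leaving group and PPh3 captures the benzylic electrophile, which avoids isolating the labile ortho-alkoxybenzyl bromide.

Step 12
Reactants: 17 [2-(benzyloxy)-5-methoxybenzyl]triphenylphosphonium bromide, 13 B-C stilbene aldehyde
Product: 19 linear bis-stilbene A-D-C-B (ring A OBn and OMe; ring C OMOM; ring B OTIPS; E/Z mixtures), via ring A benzylidenetriphenylphosphorane 18 (not isolated)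
Conditions: NaN(SiMe3)2, THF, -78 to 0 °C; then 13, -78 °C to rt
Reagents that add atoms: none
Why: Wittig olefination of the ring D aldehyde with a semistabilized ylide, the only carbonyl group present, under the same silyl-compatible base conditions as step 7.

Step 13
Reactants: 19 linear bis-stilbene A-D-C-B
Product: 20 seco bis-bibenzyl with free ring A 4-methoxyphenol (ring B OTIPS; ring C OMOM)
Conditions: H2 (1 atm), Pd/C (10 wt%), EtOAc, rt
Reagents that add atoms: none
Why: Heterogeneous hydrogenation: both stilbene C=C bonds are saturated and the aryl benzyl ether is hydrogenolysed over Pd/C in a neutral solvent in which the MOM acetal, TIPS ether and diaryl ether are inert, so that ring A carries the only free phenol.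

Step 14
Reactants: 20 seco bis-bibenzyl with free ring A 4-methoxyphenol
Product: 21 ring A p-quinone monoketal (2-alkyl-4,4-dimethoxycyclohexa-2,5-dienone; ring B OTIPS; ring C OMOM)
Conditions: PhI(OAc)2 (1.1 equiv), MeOH/CH2Cl2, 0 °C; aq. NaHCO3 work-up; Et3N-deactivated silica
Reagents that add atoms: methanol, CO
Why: Oxidative dearomatization of a 4-methoxyphenol with a trivalent iodine reagent: ligand exchange at iodine with the only free phenol, two-electron oxidation and capture by methanol at the methoxy-bearing para carbon give the p-quinone monoketal, while the aryl ethers of rings B, C and D are not oxidized at 0 °C.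

Step 15
Reactants: 21 ring A p-quinone monoketal
Product: 24 MOM-protected macrocycle (ring A: C1-OH / C2-CH2CH2 / C3-O-ring B / C4-OMe), via ring B tetrabutylammonium phenoxide 22 (not isolated), via macrocyclic dimethoxyenone adduct 23 (not isolated)
Conditions: n-Bu4NF (1.2 equiv), AcOH (1.0 equiv), THF, 21 added by syringe pump (final ca. 1 mM), 0 °C to rt; aq. NaHCO3 wash; then crude 23, pyridinium p-toluenesulfonate (cat.), 4 Å molecular sieves, dry CH2Cl2, rt
Reagents that add atoms: none
Why: Proposed new method: fluoride strips the aryl silyl ether, the ring B phenoxide of 22 adds 1,4 to C3 of the cross-conjugated dienone (the β-carbon between the arm-bearing C2 and the ketal carbon C4), and the far more basic enolate is protonated at C2 by the phenol/acetate buffer, so that neutral adduct 23 can build up in a reversible, base-catalysed equilibrium. Because H-C3 of 23 is not acidified and base can only expel the aryloxide again, aromatization is run as a separate anhydrous acid stage: ionization of one C4 methoxy group to the oxocarbenium ion, loss of H-C3 and keto-enol tautomerization give ring A of 24, in which the former carbonyl is the free OH and the surviving ketal oxygen is the OMe. The closest known reaction type is the intermolecular base-mediated conjugate addition of alcohols, thiols and stabilized carbanions to p-quinone monoketals followed by acid-induced loss of methanol to 3-substituted 4-methoxyphenols; the phenoxide nucleophile and the macrocyclic setting are the untested elements. The one ring closed is the 18-membered macrocycle, by an 18-endo-trig oxa-Michael closure at about 1 mM to hold back oligomers. The stereocentres at C2 and C3 of 23 are transient and vanish on aromatization, so nothing has to be controlled there. The step needs attack at C3 rather than at the intrinsically more reactive, unhindered C5, and only the tether favours it (the arm on C2 reaches the neighbouring carbon in the natural ortho-fused 18-membered ring, whereas C5 requires a 20-membered para-bridged ring), which makes this the main risk, while chemoselectivity is secured by the MOM ether, which leaves the ring B oxygen as the only nucleophile.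

Step 16
Reactants: 24 MOM-protected macrocycle
Product: 25 target CNP0179896.0
Conditions: HCl (aq., cat.), MeOH/THF, 45 °C
Reagents that add atoms: none
Why: Acid-catalysed acetal exchange: protonation of the MOM acetal, release of the ring C phenol and capture of the oxocarbenium ion by methanol, under conditions that leave the aryl methyl ether, the diaryl ethers and the bibenzyl bridges untouched.

**Compound list**
1 | 3,4-dihydroxybenzaldehyde | O=Cc1ccc(O)c(O)c1 | starting material
2 | 3-hydroxy-4-(methoxymethoxy)benzaldehyde | O=Cc1ccc(OCOC)c(O)c1 | intermediate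
3 | 4-fluorobenzonitrile | N#Cc1ccc(F)cc1 | starting material
4 | 4-[5-formyl-2-(methoxymethoxy)phenoxy]benzonitrile | O=Cc1ccc(OCOC)c(Oc2ccc(C#N)cc2)c1 | intermediate
5 | 3-hydroxybenzaldehyde | O=Cc1cccc(O)c1 | starting material
6 | 3-(triisopropylsilyloxy)benzaldehyde | CC(C)[Si](Oc1cccc(C=O)c1)(C(C)C)C(C)C | intermediate
7 | [3-(triisopropylsilyloxy)phenyl]methanol | CC(C)[Si](Oc1cccc(CO)c1)(C(C)C)C(C)C | intermediate
8 | 3-(triisopropylsilyloxy)benzyl bromide | CC(C)[Si](Oc1cccc(CBr)c1)(C(C)C)C(C)C | intermediate
9 | [3-(triisopropylsilyloxy)benzyl]triphenylphosphonium bromide | [Br-].CC(C)[Si](Oc1cccc(C[P+](c2ccccc2)(c2ccccc2)c2ccccc2)c1)(C(C)C)C(C)C | intermediate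
10 | ring B benzylidenetriphenylphosphorane (ylide of 9, not isolated) | CC(C)[Si](Oc1cccc(C=P(c2ccccc2)(c2ccccc2)c2ccccc2)c1)(C(C)C)C(C)C | intermediate
11 | B-C stilbene nitrile (E/Z mixture) | CC(C)[Si](Oc1cccc(C=Cc2ccc(OCOC)c(Oc3ccc(C#N)cc3)c2)c1)(C(C)C)C(C)C | intermediate
12 | N-diisobutylaluminium aldimine of 13 (not isolated) | CC(C)[Si](Oc1cccc(C=Cc2ccc(OCOC)c(Oc3ccc(C=N[Al](CC(C)C)CC(C)C)cc3)c2)c1)(C(C)C)C(C)C | intermediate
13 | B-C stilbene with ring D aldehyde (E/Z mixture) | CC(C)[Si](Oc1cccc(C=Cc2ccc(OCOC)c(Oc3ccc(C=O)cc3)c2)c1)(C(C)C)C(C)C | intermediate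
14 | 2-hydroxy-5-methoxybenzaldehyde | COc1ccc(O)c(C=O)c1 | starting material
15 | 2-(benzyloxy)-5-methoxybenzaldehyde | COc1ccc(OCc2ccccc2)c(C=O)c1 | intermediate
16 | [2-(benzyloxy)-5-methoxyphenyl]methanol | COc1ccc(OCc2ccccc2)c(CO)c1 | intermediate
17 | [2-(benzyloxy)-5-methoxybenzyl]triphenylphosphonium bromide | [Br-].COc1ccc(OCc2ccccc2)c(C[P+](c2ccccc2)(c2ccccc2)c2ccccc2)c1 | intermediate
18 | ring A benzylidenetriphenylphosphorane (ylide of 17, not isolated) | COc1ccc(OCc2ccccc2)c(C=P(c2ccccc2)(c2ccccc2)c2ccccc2)c1 | intermediate
19 | linear bis-stilbene A-D-C-B (E/Z mixtures) | COc1ccc(OCc2ccccc2)c(C=Cc2ccc(Oc3cc(C=Cc4cccc(O[Si](C(C)C)(C(C)C)C(C)C)c4)ccc3OCOC)cc2)c1 | intermediate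
20 | seco bis-bibenzyl, free ring A 4-methoxyphenol | COc1ccc(O)c(CCc2ccc(Oc3cc(CCc4cccc(O[Si](C(C)C)(C(C)C)C(C)C)c4)ccc3OCOC)cc2)c1 | intermediate
21 | ring A p-quinone monoketal | COC1(OC)C=CC(=O)C(CCc2ccc(Oc3cc(CCc4cccc(O[Si](C(C)C)(C(C)C)C(C)C)c4)ccc3OCOC)cc2)=C1 | intermediate
22 | ring B tetrabutylammonium phenoxide of the monoketal (not isolated) | COC1(OC)C=CC(=O)C(CCc2ccc(Oc3cc(CCc4cccc([O-])c4)ccc3OCOC)cc2)=C1.CCCC[N+](CCCC)(CCCC)CCCC | intermediate
23 | macrocyclic oxa-Michael adduct, 4,4-dimethoxycyclohex-2-enone ring A (transient C2/C3 stereocentres undefined, not isolated) | COC1(OC)C=CC(=O)C2C1Oc1cccc(c1)CCc1ccc(OCOC)c(c1)Oc1ccc(cc1)CC2 | intermediate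
24 | MOM-protected macrocycle | COc1ccc(O)c2c1Oc1cccc(c1)CCc1ccc(OCOC)c(c1)Oc1ccc(cc1)CC2 | intermediate
25 | CNP0179896.0 | COc1ccc(O)c2c1Oc1cccc(c1)CCc1ccc(O)c(c1)Oc1ccc(cc1)CC2 | target

Total step count: 16
Longest linear sequence: 11 steps (steps 3, 4, 5, 6, 7, 8, 12, 13, 14, 15, 16, from 3-hydroxybenzaldehyde)

**Steps most likely to fail**

**Step 15.**
- What may go wrong:
  - The phenoxide may add at the unhindered β-carbon C5 instead of C3.
  - The reversible oxa-Michael equilibrium may lie on the open-chain side.
  - The ambident phenoxide may attack through carbon.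
  - Chains may oligomerize.
  - The ketal may hydrolyse in the acid stage, which would erase the OH/OMe differentiation.
- Fallback approach (known chemistry only): the hindered ring A-ring B ether is made intermolecularly by SNAr on an ortho-fluorobenzaldehyde, and the macrocycle is closed at the A-D bridge by McMurry coupling. The detour sets out from 11 and comes back at 24.
- Ring A partner: commercial 2-fluoro-1,4-dimethoxybenzene is lithiated between F and OMe (n-BuLi, THF, -78 °C) and formylated with DMF to 2-fluoro-3,6-dimethoxybenzaldehyde F1. BCl3 in CH2Cl2 cleaves only the methyl ether chelated to the formyl group and gives 2-fluoro-6-hydroxy-3-methoxybenzaldehyde F2. BnBr/K2CO3 then gives 6-(benzyloxy)-2-fluoro-3-methoxybenzaldehyde F3.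
- B-C-D partner: in parallel, 11 is hydrogenated at the alkene only (H2, Pd/C, EtOAc, 1 atm) to the B-C bibenzyl nitrile F4. This is reduced with i-Bu2AlH to the B-C bibenzyl aldehyde F5 and desilylated (n-Bu4NF, AcOH, THF) to the ring B phenol aldehyde F6.
- Union and closure: F6 displaces the formyl-activated fluoride of F3 (K2CO3, DMF, 110 °C) to give the A-B-C-D dialdehyde F7. Low-valent titanium (TiCl4, Zn, pyridine, THF, reflux, slow addition) couples the two formyl groups to the macrocyclic A-D stilbene F8. H2 over Pd/C saturates the alkene and removes the benzyl ether, which gives 24.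

**Step 1.**
- What may go wrong: incomplete discrimination between the two phenolic oxygens, and double alkylation.
- Fallback: the order of ether formation and protection is inverted, so that no selective protection is needed. The detour sets out from 1 (with 3) and comes back at 4. Compound 1 is converted with two equivalents of KOt-Bu in DMSO into its dianion, in which the 3-oxide is not delocalized into the formyl group and is the more nucleophilic centre (the principle behind the known 3-O-selective alkylation of this dianion). SNAr with one equivalent of 3 at 70 °C should give 4-(5-formyl-2-hydroxyphenoxy)benzonitrile F9. The single remaining phenol is then protected (MOMCl, i-Pr2NEt, CH2Cl2) to give 4.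

**Step 8.**
- What may go wrong: over-reduction of the aluminated imine, incomplete imine hydrolysis at the mild pH imposed by the MOM acetal, or loss of the MOM group if the pH is lowered.
- Fallback: an ester replaces the nitrile as the masked ring D aldehyde, and the oxidation level is adjusted in two unambiguous stages. The detour sets out from 2 and comes back at 13. Compound 2 and commercial methyl 4-fluorobenzoate (K2CO3, DMF, 130 °C, SNAr) give methyl 4-[5-formyl-2-(methoxymethoxy)phenoxy]benzoate F10. Wittig olefination with ylide 10 gives the B-C stilbene methyl ester F11. LiAlH4 in THF at 0 °C gives the B-C stilbene benzylic alcohol F12, and MnO2 in CH2Cl2 oxidizes it to 13.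

**Further compounds**
F1 | step 15 | 2-fluoro-3,6-dimethoxybenzaldehyde | COc1ccc(OC)c(C=O)c1F
F2 | step 15 | 2-fluoro-6-hydroxy-3-methoxybenzaldehyde | COc1ccc(O)c(C=O)c1F
F3 | step 15 | 6-(benzyloxy)-2-fluoro-3-methoxybenzaldehyde | COc1ccc(OCc2ccccc2)c(C=O)c1F
F4 | step 15 | B-C bibenzyl nitrile | CC(C)[Si](Oc1cccc(CCc2ccc(OCOC)c(Oc3ccc(C#N)cc3)c2)c1)(C(C)C)C(C)C
F5 | step 15 | B-C bibenzyl aldehyde | CC(C)[Si](Oc1cccc(CCc2ccc(OCOC)c(Oc3ccc(C=O)cc3)c2)c1)(C(C)C)C(C)C
F6 | step 15 | ring B phenol aldehyde | Oc1cccc(CCc2ccc(OCOC)c(Oc3ccc(C=O)cc3)c2)c1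
F7 | step 15 | A-B-C-D dialdehyde | COc1ccc(OCc2ccccc2)c(C=O)c1Oc1cccc(CCc2ccc(OCOC)c(Oc3ccc(C=O)cc3)c2)c1
F8 | step 15 | macrocyclic A-D stilbene (ring A OBn, ring C OMOM, E/Z undefined) | COc1ccc(OCc3ccccc3)c2c1Oc1cccc(c1)CCc1ccc(OCOC)c(c1)Oc1ccc(cc1)C=C2
F9 | step 1 | 4-(5-formyl-2-hydroxyphenoxy)benzonitrile | O=Cc1ccc(O)c(Oc2ccc(C#N)cc2)c1
F10 | step 8 | methyl 4-[5-formyl-2-(methoxymethoxy)phenoxy]benzoate | O=Cc1ccc(OCOC)c(Oc2ccc(C(=O)OC)cc2)c1
F11 | step 8 | B-C stilbene methyl ester (E/Z mixture) | CC(C)[Si](Oc1cccc(C=Cc2ccc(OCOC)c(Oc3ccc(C(=O)OC)cc3)c2)c1)(C(C)C)C(C)C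
F12 | step 8 | B-C stilbene benzylic alcohol (E/Z mixture) | CC(C)[Si](Oc1cccc(C=Cc2ccc(OCOC)c(Oc3ccc(CO)cc3)c2)c1)(C(C)C)C(C)C
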